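The ring is closed last, at C5–C6, by a SmI2 aldehyde–alkene reductive cyclisation. The route below is a proposal and has not been run; no step is claimed as measured.

Everything rests on closing the ten-membered carbocycle last, across C5–C6 (germacrane numbering), by a SmI2 aldehyde–alkene reductive cyclisation. The step exploits the furanone ring (O, C3, C2, C1, C10): its exocyclic C4=C5 methylene is cross-conjugated with the C2=C3–C1=O enone, a 1,6-acceptor whose terminus is the future ring CH2, so the C6 ketyl joins it and gives the macrocycle, the C6 carbinol and, on protonation, C4 in one operation. The precursor is an open-chain C6 aldehyde carrying the C7 acrylate, the C8 angelate and the intact furanone, assembled from (S)-citramalic acid, an enyne and an allylic bromide; acid then closes the lactone.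

Key step: step 14

Remark: germacrane numbering is used throughout: C1 (furanone C=O), C2=C3, C4 (bears C15H2OH), C5 (CH2), C6 (lactone O–CH), C7, C8 (angelate), C9, C10 (quaternary, methyl C14, furanone O), C11(=C13H2), C12 (lactone C=O); the target is (4S,6R,7S,8R,10S).
Assumption: the four carbon building blocks and all reagents named are taken as purchasable.

Step 1
Reactants: 1 (S)-citramalic acid [(2S)-2-hydroxy-2-methylbutanedioic acid]
Product: 2 [(4S)-2,2,4-trimethyl-5-oxo-1,3-dioxolan-4-yl]acetic acid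
Conditions: 2,2-dimethoxypropane, PPTS (cat.), rt
Reagents that add atoms: 2,2-dimethoxypropane, COC(C)(C)OC
Why: Acid-catalysed acetonide (1,3-dioxolan-4-one) formation engages only the α-hydroxy acid unit, so the C1 and C8 carboxyl groups are differentiated and the quaternary C10 centre of the chiral pool acid is untouched.

Step 2
Reactants: 2 [(4S)-2,2,4-trimethyl-5-oxo-1,3-dioxolan-4-yl]acetic acid
Product: 4 (3S)-3-hydroxy-3-methyloxolan-2-one, via hydroxyethyl dioxolanone 3 (not isolated)
Conditions: BH3·SMe2, THF, 0 °C to rt; MeOH; then TsOH·H2O (cat.), CH2Cl2, rt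
Reagents that add atoms: none
Why: Chemoselective borane reduction of the free acid beside the dioxolanone, then acid-catalysed translactonisation of the primary alcohol onto the activated acyl group with loss of acetone; C10 is not involved.

Step 3
Reactants: 5 2-bromoprop-2-en-1-ol
Product: 6 1-{[(2-bromoprop-2-en-1-yl)oxy]methyl}-4-methoxybenzene
Conditions: NaH, 4-methoxybenzyl chloride, Bu4NI (cat.), THF, 0 °C to rt
Reagents that add atoms: 4-methoxybenzyl chloride, COc1ccc(CCl)cc1
Why: Williamson ether synthesis on the primary allylic alkoxide; the vinyl bromide is inert under these conditions.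

Step 4
Reactants: 6 1-{[(2-bromoprop-2-en-1-yl)oxy]methyl}-4-methoxybenzene
Product: 8 1-methoxy-4-{[(2-methylidenebut-3-yn-1-yl)oxy]methyl}benzene, via trimethylsilyl enyne 7 (not isolated)
Conditions: ethynyltrimethylsilane, Pd(PPh3)2Cl2 (3 mol%), CuI (5 mol%), Et3N, THF, rt; then K2CO3 (cat.), MeOH, rt
Reagents that add atoms: ethynyltrimethylsilane, C#C[Si](C)(C)C
Why: Sonogashira coupling at the vinyl bromide installs C2–C3, and methanolysis of the C–Si bond frees the terminal alkyne.

Step 5
Reactants: 4 (3S)-3-hydroxy-3-methyloxolan-2-one; 8 1-methoxy-4-{[(2-methylidenebut-3-yn-1-yl)oxy]methyl}benzene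
Product: 9 (6S)-6,8-dihydroxy-2-{[(4-methoxyphenyl)methoxy]methyl}-6-methyloct-1-en-3-yn-5-one
Conditions: 8 (2.3 equiv), n-BuLi (2.2 equiv), THF, −78 °C; then 4, −78 to −40 °C; aq. NH4Cl
Reagents that add atoms: none
Why: Lithium acetylide addition to a γ-lactone should stop at the lithium hemiketal, so one acyl substitution gives the ynone on quench; the first equivalent of acetylide only deprotonates the tertiary hydroxyl, and C10 has no α-hydrogen to lose.

Step 6
Reactants: 9 (6S)-6,8-dihydroxy-2-{[(4-methoxyphenyl)methoxy]methyl}-6-methyloct-1-en-3-yn-5-one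
Product: 10 (2S)-2-(2-hydroxyethyl)-5-{3-[(4-methoxyphenyl)methoxy]prop-1-en-2-yl}-2-methylfuran-3(2H)-one
Conditions: AuCl3 (5 mol%), CH2Cl2, rt
Reagents that add atoms: none
Why: Gold-catalysed 5-endo-dig cycloisomerisation of the γ-hydroxy ynone: the tertiary C10 hydroxyl adds to C3 and protodeauration gives the 3(2H)-furanone, whereas the primary hydroxyl would have to close a seven-membered ring.

Step 7
Reactants: 10 (2S)-2-(2-hydroxyethyl)-5-{3-[(4-methoxyphenyl)methoxy]prop-1-en-2-yl}-2-methylfuran-3(2H)-one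
Product: 11 [(2S)-5-{3-[(4-methoxyphenyl)methoxy]prop-1-en-2-yl}-2-methyl-3-oxo-2,3-dihydrofuran-2-yl]acetaldehyde
Conditions: Dess–Martin periodinane, NaHCO3, CH2Cl2, 0 °C; used without storage
Reagents that add atoms: none
Why: Dess–Martin oxidation under buffered, non-basic conditions should give the C8 aldehyde without β-elimination of the furanone oxygen.

Step 8
Reactants: 12 tert-butyl prop-2-enoate (tert-butyl acrylate); 13 {[tert-butyl(dimethyl)silyl]oxy}acetaldehyde
Product: 14 tert-butyl 4-{[tert-butyl(dimethyl)silyl]oxy}-3-hydroxy-2-methylidenebutanoate (racemic)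
Conditions: DABCO (0.5 equiv), 1,4-dioxane/H2O, rt
Reagents that add atoms: none
Why: Morita–Baylis–Hillman reaction of the activated α-silyloxy aldehyde with the acrylate; the racemic carbinol centre is erased in the next step.

Step 9
Reactants: 14 tert-butyl 4-{[tert-butyl(dimethyl)silyl]oxy}-3-hydroxy-2-methylidenebutanoate
Product: 15 tert-butyl (2Z)-2-(bromomethyl)-4-{[tert-butyl(dimethyl)silyl]oxy}but-2-enoate
Conditions: NBS, Me2S, CH2Cl2, 0 °C to rt
Reagents that add atoms: N-bromosuccinimide, BrN1C(=O)CCC1=O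
Why: Corey–Kim-type activation of the allylic alcohol and SN2′ attack of bromide give the rearranged primary allylic bromide as the more stable Z isomer (CH2OTBS trans to the ester).

Step 10
Reactants: 11 [(2S)-5-{3-[(4-methoxyphenyl)methoxy]prop-1-en-2-yl}-2-methyl-3-oxo-2,3-dihydrofuran-2-yl]acetaldehyde; 15 tert-butyl (2Z)-2-(bromomethyl)-4-{[tert-butyl(dimethyl)silyl]oxy}but-2-enoate
Product: 17 tert-butyl (3S,4R)-3-({[tert-butyl(dimethyl)silyl]oxy}methyl)-4-hydroxy-5-[(2S)-5-{3-[(4-methoxyphenyl)methoxy]prop-1-en-2-yl}-2-methyl-3-oxo-2,3-dihydrofuran-2-yl]-2-methylidenepentanoate, via trimethylsilyl ether 16 (not isolated)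
Conditions: CrCl2 (10 mol%), chiral 1,8-bis(4,5-dihydrooxazol-2-yl)carbazole ligand (12 mol%), Mn powder (2 equiv), i-Pr2NEt (30 mol%), TMSCl (2 equiv), THF, rt; then 1 M HCl, THF, 0 °C
Reagents that add atoms: none
Why: Catalytic asymmetric Nozaki–Hiyama–Kishi 2-(alkoxycarbonyl)allylation: the (Z)-allylchromium should add through a Zimmerman–Traxler chair to give the syn C7/C8 relationship, the ligand enantiomer is chosen for the aldehyde face that gives C8 R (hence C7 S), and the tert-butyl ester stops lactonisation of the new hydroxyl onto C12.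

Step 11
Reactants: 17 tert-butyl (3S,4R)-3-({[tert-butyl(dimethyl)silyl]oxy}methyl)-4-hydroxy-5-[(2S)-5-{3-[(4-methoxyphenyl)methoxy]prop-1-en-2-yl}-2-methyl-3-oxo-2,3-dihydrofuran-2-yl]-2-methylidenepentanoate
Product: 18 tert-butyl (3S,4R)-3-({[tert-butyl(dimethyl)silyl]oxy}methyl)-5-[(2S)-5-{3-[(4-methoxyphenyl)methoxy]prop-1-en-2-yl}-2-methyl-3-oxo-2,3-dihydrofuran-2-yl]-4-{[(2Z)-2-methylbut-2-enoyl]oxy}-2-methylidenepentanoate
Conditions: angelic acid, 2,4,6-trichlorobenzoyl chloride, Et3N, toluene, rt; then 17, 80 °C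
Reagents that add atoms: angelic acid [(2Z)-2-methylbut-2-enoic acid], C/C=C(/C)C(=O)O
Why: Yamaguchi esterification through the preformed mixed anhydride acylates the hindered C8 hydroxyl; leaving out DMAP and excess base should limit Z to E isomerisation to the tiglate.

Step 12
Reactants: 18 (the angelate of 17)
Product: 19 tert-butyl (3S,4R)-3-(hydroxymethyl)-5-[(2S)-5-{3-[(4-methoxyphenyl)methoxy]prop-1-en-2-yl}-2-methyl-3-oxo-2,3-dihydrofuran-2-yl]-4-{[(2Z)-2-methylbut-2-enoyl]oxy}-2-methylidenepentanoate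
Conditions: HF·pyridine, pyridine, THF, 0 °C to rt
Reagents that add atoms: none
Why: Selective desilylation: buffered HF·pyridine cleaves the primary TBS ether while the PMB ether, tert-butyl ester and angelate are stable.

Step 13
Reactants: 19 (the C6 primary alcohol)
Product: 20 tert-butyl (3R,4R)-3-formyl-5-[(2S)-5-{3-[(4-methoxyphenyl)methoxy]prop-1-en-2-yl}-2-methyl-3-oxo-2,3-dihydrofuran-2-yl]-4-{[(2Z)-2-methylbut-2-enoyl]oxy}-2-methylidenepentanoate
Conditions: Dess–Martin periodinane, NaHCO3, CH2Cl2, 0 °C; crude aldehyde used at once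
Reagents that add atoms: none
Why: Buffered Dess–Martin oxidation should give the α-branched, β-acyloxy aldehyde without epimerisation at C7 or elimination of the angelate (the descriptor at C7 changes only because the CIP priority of C6 rises).

Step 14
Reactants: 20 (the C6 aldehyde)
Product: 21 tert-butyl (4S,6R,7S,8R,10S)-6-hydroxy-15-[(4-methoxyphenyl)methoxy]-8-{[(2Z)-2-methylbut-2-enoyl]oxy}-1-oxo-3,10-epoxygermacra-2,11(13)-dien-12-oate (ten-membered ring closed, lactone still open)
Conditions: SmI2 (3 equiv), t-BuOH (5 equiv), THF, 0 °C, slow addition of 20 by syringe pump (final 0.2 mM); aq. NH4Cl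
Reagents that add atoms: none
Why: SmI2 reduces the C6 aldehyde to a samarium ketyl whose carbon adds to C5, the unsubstituted terminus of the C4=C5 methylene that is cross-conjugated with the furanone (a 1,6-acceptor); a second electron gives the samarium dienolate, which t-BuOH protonates at C4 (initial reduction of the dienone instead would lead to the same C5–C6 bond). The closest known reaction type is the SmI2 ketyl–olefin (carbonyl–alkene) reductive cyclisation onto electron-poor alkenes, established for five- to eight-membered carbocycles. The ten-membered carbocycle C1–C10 (a nine-membered oxacycle when counted through the furanone oxygen) closes in the endo-trig mode, the radical attacking the terminal alkene carbon. C6 is set by a lactone-like chelate in which trivalent samarium bridges the ketyl oxygen and the tert-butyl ester carbonyl, so that C5 bonds on the face anti to the C7–C8 bond (6R, H6 trans to H7). C4 is set by delivery of the proton from alcohol bound to the C6 samarium alkoxide, that is on the face cis to O6 (4S). The step needs intramolecular addition to beat capture of the ketyl by the acrylate of a second molecule, pinacol coupling and simple reduction; slow addition at high dilution, the absence of HMPA, the hindered 2-substituted tert-butyl acrylate and the rigid furanone with its quaternary C10, which holds C5 near C6, are meant to secure this.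

Step 15
Reactants: 21 (the macrocyclic hydroxy tert-butyl ester)
Product: 22 (4S,6R,7S,8R,10S)-15-hydroxy-8-{[(2Z)-2-methylbut-2-enoyl]oxy}-1-oxo-3,10-epoxygermacra-2,11(13)-dien-12,6-olide (CNP0108636.1)
Conditions: TFA/CH2Cl2 (1:4), anisole (10 equiv), 0 °C to rt; then aq. NaHCO3
Reagents that add atoms: none
Why: Global acidolysis removes the tert-butyl ester and the PMB ether (anisole traps both cations), and the freed γ-hydroxy acid should lactonise spontaneously to the α-methylene-γ-butyrolactone; no stereocentre is touched.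

Compound list
1 | (S)-citramalic acid, (2S)-2-hydroxy-2-methylbutanedioic acid | OC(=O)C[C@](C)(O)C(=O)O | starting material
2 | [(4S)-2,2,4-trimethyl-5-oxo-1,3-dioxolan-4-yl]acetic acid | OC(=O)C[C@]1(C)OC(C)(C)OC1=O | intermediate
3 | (5S)-5-(2-hydroxyethyl)-2,2,5-trimethyl-1,3-dioxolan-4-one | OCC[C@]1(C)OC(C)(C)OC1=O | intermediate (not isolated)
4 | (3S)-3-hydroxy-3-methyloxolan-2-one | C[C@]1(O)CCOC1=O | intermediate
5 | 2-bromoprop-2-en-1-ol | OCC(Br)=C | starting material
6 | 1-{[(2-bromoprop-2-en-1-yl)oxy]methyl}-4-methoxybenzene | C=C(Br)COCc1ccc(OC)cc1 | intermediate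
7 | (3-{[(4-methoxyphenyl)methoxy]methyl}but-3-en-1-yn-1-yl)trimethylsilane | C[Si](C)(C)C#CC(=C)COCc1ccc(OC)cc1 | intermediate (not isolated)
8 | 1-methoxy-4-{[(2-methylidenebut-3-yn-1-yl)oxy]methyl}benzene | C#CC(=C)COCc1ccc(OC)cc1 | intermediate
9 | (6S)-6,8-dihydroxy-2-{[(4-methoxyphenyl)methoxy]methyl}-6-methyloct-1-en-3-yn-5-one | OCC[C@](C)(O)C(=O)C#CC(=C)COCc1ccc(OC)cc1 | intermediate
10 | (2S)-2-(2-hydroxyethyl)-5-{3-[(4-methoxyphenyl)methoxy]prop-1-en-2-yl}-2-methylfuran-3(2H)-one | OCC[C@]1(C)OC(=CC1=O)C(=C)COCc1ccc(OC)cc1 | intermediate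
11 | [(2S)-5-{3-[(4-methoxyphenyl)methoxy]prop-1-en-2-yl}-2-methyl-3-oxo-2,3-dihydrofuran-2-yl]acetaldehyde | O=CC[C@]1(C)OC(=CC1=O)C(=C)COCc1ccc(OC)cc1 | intermediate
12 | tert-butyl prop-2-enoate | C=CC(=O)OC(C)(C)C | starting material
13 | {[tert-butyl(dimethyl)silyl]oxy}acetaldehyde | O=CCO[Si](C)(C)C(C)(C)C | starting material
14 | tert-butyl 4-{[tert-butyl(dimethyl)silyl]oxy}-3-hydroxy-2-methylidenebutanoate (racemic) | C=C(C(=O)OC(C)(C)C)C(O)CO[Si](C)(C)C(C)(C)C | intermediate
15 | tert-butyl (2Z)-2-(bromomethyl)-4-{[tert-butyl(dimethyl)silyl]oxy}but-2-enoate | BrC/C(=C\CO[Si](C)(C)C(C)(C)C)C(=O)OC(C)(C)C | intermediate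
16 | trimethylsilyl ether of 17 at the C8 oxygen, (3S,4R) | C=C(C(=O)OC(C)(C)C)[C@@H](CO[Si](C)(C)C(C)(C)C)[C@H](O[Si](C)(C)C)C[C@]1(C)OC(=CC1=O)C(=C)COCc1ccc(OC)cc1 | intermediate (not isolated)
17 | tert-butyl (3S,4R)-3-({[tert-butyl(dimethyl)silyl]oxy}methyl)-4-hydroxy-5-[(2S)-5-{3-[(4-methoxyphenyl)methoxy]prop-1-en-2-yl}-2-methyl-3-oxo-2,3-dihydrofuran-2-yl]-2-methylidenepentanoate | C=C(C(=O)OC(C)(C)C)[C@@H](CO[Si](C)(C)C(C)(C)C)[C@H](O)C[C@]1(C)OC(=CC1=O)C(=C)COCc1ccc(OC)cc1 | intermediate
18 | tert-butyl (3S,4R)-3-({[tert-butyl(dimethyl)silyl]oxy}methyl)-5-[(2S)-5-{3-[(4-methoxyphenyl)methoxy]prop-1-en-2-yl}-2-methyl-3-oxo-2,3-dihydrofuran-2-yl]-4-{[(2Z)-2-methylbut-2-enoyl]oxy}-2-methylidenepentanoate | C=C(C(=O)OC(C)(C)C)[C@@H](CO[Si](C)(C)C(C)(C)C)[C@H](OC(=O)/C(C)=C\C)C[C@]1(C)OC(=CC1=O)C(=C)COCc1ccc(OC)cc1 | intermediate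
19 | tert-butyl (3S,4R)-3-(hydroxymethyl)-5-[(2S)-5-{3-[(4-methoxyphenyl)methoxy]prop-1-en-2-yl}-2-methyl-3-oxo-2,3-dihydrofuran-2-yl]-4-{[(2Z)-2-methylbut-2-enoyl]oxy}-2-methylidenepentanoate | C=C(C(=O)OC(C)(C)C)[C@@H](CO)[C@H](OC(=O)/C(C)=C\C)C[C@]1(C)OC(=CC1=O)C(=C)COCc1ccc(OC)cc1 | intermediate
20 | tert-butyl (3R,4R)-3-formyl-5-[(2S)-5-{3-[(4-methoxyphenyl)methoxy]prop-1-en-2-yl}-2-methyl-3-oxo-2,3-dihydrofuran-2-yl]-4-{[(2Z)-2-methylbut-2-enoyl]oxy}-2-methylidenepentanoate | C=C(C(=O)OC(C)(C)C)[C@@H](C=O)[C@H](OC(=O)/C(C)=C\C)C[C@]1(C)OC(=CC1=O)C(=C)COCc1ccc(OC)cc1 | intermediate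
21 | tert-butyl (4S,6R,7S,8R,10S)-6-hydroxy-15-[(4-methoxyphenyl)methoxy]-8-{[(2Z)-2-methylbut-2-enoyl]oxy}-1-oxo-3,10-epoxygermacra-2,11(13)-dien-12-oate | C=C(C(=O)OC(C)(C)C)[C@H]1[C@H](O)C[C@@H](COCc2ccc(OC)cc2)C3=CC(=O)[C@](C)(C[C@H]1OC(=O)/C(C)=C\C)O3 | intermediate
22 | (4S,6R,7S,8R,10S)-15-hydroxy-8-{[(2Z)-2-methylbut-2-enoyl]oxy}-1-oxo-3,10-epoxygermacra-2,11(13)-dien-12,6-olide (CNP0108636.1) | C=C1C(=O)O[C@@H]2C[C@@H](CO)C3=CC(=O)[C@](C)(C[C@@H](OC(=O)/C(C)=C\C)[C@@H]12)O3 | target

Total step count: 15. Longest linear sequence: 11 steps (1, 2, 5, 6, 7, 10, 11, 12, 13, 14, 15); the enyne (steps 3–4) and the allylic bromide (steps 8–9) are made in two-step side branches.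

Steps most likely to fail

1. Step 14. The ketyl may be captured by the acrylate of a second molecule and oligomerise before it reaches C5. The aldehyde may also be reduced without C–C bond formation, the angelate may be lost by β-elimination from the enolisable aldehyde, or the facial selectivity at C6 or C4 may be low. The fallback sets out from 20 and returns at 22, and changes the order of events so that the ring is closed on the free acid. TFA/anisole in CH2Cl2 removes the tert-butyl ester and the PMB ether from 20 to give the formyl acid F1, which is expected to sit in equilibrium with its cyclic hydroxy-lactone form. As its sodium carboxylate (NaHCO3) the acrylic unit is no longer a radical acceptor. SmI2/t-BuOH in THF at high dilution, followed by work-up with 1 M HCl, should then close C5–C6 and lactonise O6 onto C12 in the same flask.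

2. Step 10. Enantio- or diastereocontrol may erode against the remote C10 centre, or the furanone oxygen may be lost from 11 by β-elimination under the amine and silyl chloride conditions. The fallback sets out from 11 and 15 and returns at 17. It uses an indium-mediated Barbier allylation (In powder, THF/H2O, rt), which needs no base and no silyl chloride and should keep the syn preference of the (Z)-allyl metal. This should give 17 together with its (3R,4S) diastereomer F2, and the two are separated by chromatography before step 11.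

3. Step 11. The angeloyl group may isomerise from Z to E (tiglate), or acylation of the hindered C8 hydroxyl may be slow. The fallback sets out from 17 and returns at 18, and builds the angelate on the oxygen instead. Steglich esterification (DCC, DMAP, CH2Cl2) of 17 with 2-[bis(2,2,2-trifluoroethoxy)phosphoryl]propanoic acid gives the phosphonate ester F3. Still–Gennari olefination with acetaldehyde (KN(SiMe3)2, 18-crown-6, THF, −78 °C) should then form the Z-trisubstituted alkene.

Further compounds
F1 | step 14 | (3R,4R)-3-formyl-5-[(2S)-5-(3-hydroxyprop-1-en-2-yl)-2-methyl-3-oxo-2,3-dihydrofuran-2-yl]-4-{[(2Z)-2-methylbut-2-enoyl]oxy}-2-methylidenepentanoic acid (open form of the hydroxy-lactone) | C=C(C(=O)O)[C@@H](C=O)[C@H](OC(=O)/C(C)=C\C)C[C@]1(C)OC(=CC1=O)C(=C)CO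
F2 | step 10 | tert-butyl (3R,4S)-3-({[tert-butyl(dimethyl)silyl]oxy}methyl)-4-hydroxy-5-[(2S)-5-{3-[(4-methoxyphenyl)methoxy]prop-1-en-2-yl}-2-methyl-3-oxo-2,3-dihydrofuran-2-yl]-2-methylidenepentanoate | C=C(C(=O)OC(C)(C)C)[C@H](CO[Si](C)(C)C(C)(C)C)[C@@H](O)C[C@]1(C)OC(=CC1=O)C(=C)COCc1ccc(OC)cc1
F3 | step 11 | 2-[bis(2,2,2-trifluoroethoxy)phosphoryl]propanoate ester of 17 at the C8 oxygen (mixture at the phosphonate α-carbon) | C=C(C(=O)OC(C)(C)C)[C@@H](CO[Si](C)(C)C(C)(C)C)[C@H](OC(=O)C(C)P(=O)(OCC(F)(F)F)OCC(F)(F)F)C[C@]1(C)OC(=CC1=O)C(=C)COCc1ccc(OC)cc1
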